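**Plan**

1. The last cut is the 4'-O–Si bond. Before it, the C3=C4 bond of the pyran ring is cut by ring-closing metathesis. This works because that alkene joins the carbon on C4a to the carbon on the quaternary C2 hanging from O1, so the 2,2-dimethyl-2H-chromene hides an ortho-vinyl aryl 1,1-dimethylallyl ether.
2. Further cuts: O1–C2 (tertiary propargyl ether, then semihydrogenation), C4a–vinyl (Stille coupling of an aryl iodide), C8–prenyl (Claisen shift from the same oxygen O1), and the aryl–carbonyl bond (aryllithium plus aldehyde).
3. Forward: phloroglucinol tris-MOM ether is lithiated, joined to silyl-protected 4-hydroxybenzaldehyde, oxidised and unmasked to the trihydroxybenzophenone.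
4. The para oxygen is then used twice: first to deliver prenyl to carbon (ether, iodination of one ortho carbon, Claisen shift to the other), then, after vinylation of the iodide, as the tertiary allyl ether.
5. The pyran is the only ring formed and is closed in the penultimate step; desilylation ends the route.
6. Stereochemistry: the target has no stereocentre, and the C3=C4 alkene is cis by ring constraint, so nothing has to be controlled.

Key step: step 13

Remark: because the target is achiral, "single enantiomer" reduces to the constitution shown; the 4'-phenol is carried as a triisopropylsilyl ether, since a tert-butyldimethylsilyl ether of a 4-acylphenol is unlikely to outlast the methanolic acid and amidine-base steps.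

**Route**

Step 1
Reactants: 1 4-hydroxybenzaldehyde
Product: 2 4-(triisopropylsilyloxy)benzaldehyde
Conditions: TIPSCl, imidazole, DMF, rt
Reagents that add atoms: triisopropylsilyl chloride, CC(C)[Si](Cl)(C(C)C)C(C)C
Why: Silylation of a phenol with a trialkylsilyl chloride and imidazole is routine, and the triisopropylsilyl group is chosen because this ether must later outlast an aryllithium, methanolic acid and an amidine base.

Step 2
Reactants: 3 phloroglucinol
Product: 4 1,3,5-tris(methoxymethoxy)benzene
Conditions: MOMCl, i-Pr2NEt, DMF, 0 °C → rt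
Reagents that add atoms: chloromethyl methyl ether, COCCl
Why: Base-mediated O-alkylation of the three phenols with the hard chloromethyl ether (Williamson-type acetal formation) should give the symmetric tris-MOM ether, whose acetal oxygens protect the phenols and direct the metalation that follows.

Step 3
Reactants: 4 1,3,5-tris(methoxymethoxy)benzene; 2 4-(triisopropylsilyloxy)benzaldehyde
Product: 6 rac-[4-(triisopropylsilyloxy)phenyl][2,4,6-tris(methoxymethoxy)phenyl]methanol, via 2,4,6-tris(methoxymethoxy)phenyllithium 5 (not isolated)
Conditions: n-BuLi, THF, 0 °C; then 2, −78 °C → 0 °C; H2O quench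
Reagents that add atoms: none
Why: Directed ortho-lithiation removes the ring proton flanked by two MOM ethers, and 1,2-addition of aryllithium 5 to the non-enolisable aldehyde forms the aryl–carbon bond and a racemic carbinol centre that the next oxidation erases.

Step 4
Reactants: 6 rac-[4-(triisopropylsilyloxy)phenyl][2,4,6-tris(methoxymethoxy)phenyl]methanol
Product: 7 [4-(triisopropylsilyloxy)phenyl][2,4,6-tris(methoxymethoxy)phenyl]methanone
Conditions: Dess–Martin periodinane, NaHCO3, CH2Cl2, 0 °C → rt
Reagents that add atoms: none
Why: Dess–Martin oxidation of the doubly benzylic secondary alcohol should proceed under bicarbonate buffering, which keeps the MOM acetals and the easily ionised electron-rich benzhydrol away from acid.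

Step 5
Reactants: 7 [4-(triisopropylsilyloxy)phenyl][2,4,6-tris(methoxymethoxy)phenyl]methanone
Product: 8 (2,4,6-trihydroxyphenyl)[4-(triisopropylsilyloxy)phenyl]methanone
Conditions: HCl (ca. 1 M in MeOH), 50 °C
Reagents that add atoms: none
Why: Acid-catalysed acetal exchange with methanol (MOM deprotection) should release the three phenols, the two ortho ones assisted by the carbonyl, while the hindered silyl ether on the weakly basic acylphenol oxygen is expected to persist in dilute methanolic acid.

Step 6
Reactants: 8 (2,4,6-trihydroxyphenyl)[4-(triisopropylsilyloxy)phenyl]methanone; 9 3-chloro-3-methylbut-1-yne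
Product: 10 [2,6-dihydroxy-4-(2-methylbut-3-yn-2-yloxy)phenyl][4-(triisopropylsilyloxy)phenyl]methanone
Conditions: CuCl2·2H2O (cat.), DBU (1.2 equiv), MeCN, 0 °C
Reagents that add atoms: none
Why: Copper-catalysed propargylic etherification (copper acetylide to allenylidene, attacked at its tertiary carbon) should alkylate only the hydroxyl para to the carbonyl, because one equivalent of DBU ionises this most acidic, non-hydrogen-bonded phenol and leaves the two ortho hydroxyls untouched.

Step 7
Reactants: 10 [2,6-dihydroxy-4-(2-methylbut-3-yn-2-yloxy)phenyl][4-(triisopropylsilyloxy)phenyl]methanone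
Product: 11 [2,6-dihydroxy-4-(2-methylbut-3-en-2-yloxy)phenyl][4-(triisopropylsilyloxy)phenyl]methanone
Conditions: H2 (1 atm), Lindlar catalyst, quinoline, EtOAc, rt
Reagents that add atoms: none
Why: Lindlar semihydrogenation over lead-poisoned palladium with quinoline should stop at the alkene because the terminal alkyne is bound far more strongly than its product, giving the 1,1-dimethylallyl ether needed for the sigmatropic shift.

Step 8
Reactants: 11 [2,6-dihydroxy-4-(2-methylbut-3-en-2-yloxy)phenyl][4-(triisopropylsilyloxy)phenyl]methanone
Product: 12 [2,6-dihydroxy-3-iodo-4-(2-methylbut-3-en-2-yloxy)phenyl][4-(triisopropylsilyloxy)phenyl]methanone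
Conditions: NIS (1.0 equiv), MeCN, −20 → 0 °C, dark
Reagents that add atoms: N-iodosuccinimide, O=C1CCC(=O)N1I
Why: Electrophilic aromatic iodination at one of the two equivalent, triply activated ring positions should stop after one substitution because the iodine withdraws electron density and pushes the bulky tertiary alkoxy group over the remaining position, while the monosubstituted alkene has no hydroxyl within reach for iodoetherification.

Step 9
Reactants: 12 [2,6-dihydroxy-3-iodo-4-(2-methylbut-3-en-2-yloxy)phenyl][4-(triisopropylsilyloxy)phenyl]methanone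
Product: 14 [2,4,6-trihydroxy-3-iodo-5-(3-methylbut-2-en-1-yl)phenyl][4-(triisopropylsilyloxy)phenyl]methanone, via Claisen cyclohexadienone 13 (not isolated)
Conditions: toluene, 110 °C
Reagents that add atoms: none
Why: Aromatic Claisen rearrangement moves the allyl unit by a [3,3] shift to the only unsubstituted ortho carbon with allylic inversion, so the tertiary ether delivers a prenyl group and enolisation of dienone 13 restores the phenol, whereas a shift to the iodinated carbon can only revert.

Step 10
Reactants: 14 [2,4,6-trihydroxy-3-iodo-5-(3-methylbut-2-en-1-yl)phenyl][4-(triisopropylsilyloxy)phenyl]methanone; 15 tributyl(vinyl)stannane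
Product: 16 [2,4,6-trihydroxy-3-(3-methylbut-2-en-1-yl)-5-vinylphenyl][4-(triisopropylsilyloxy)phenyl]methanone
Conditions: Pd(PPh3)4 (5 mol %), BHT (cat.), toluene, 90 °C
Reagents that add atoms: none
Why: Stille cross-coupling transfers the small vinyl group from tin to the aryl iodide under neutral conditions, which the free phenols, the prenyl alkene and the silyl ether tolerate and under which no phenoxide forms that could slow oxidative addition or attack the silyl ether.

Step 11
Reactants: 16 [2,4,6-trihydroxy-3-(3-methylbut-2-en-1-yl)-5-vinylphenyl][4-(triisopropylsilyloxy)phenyl]methanone; 9 3-chloro-3-methylbut-1-yne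
Product: 17 [2,6-dihydroxy-4-(2-methylbut-3-yn-2-yloxy)-3-(3-methylbut-2-en-1-yl)-5-vinylphenyl][4-(triisopropylsilyloxy)phenyl]methanone
Conditions: CuCl2·2H2O (cat.), DBU (1.2 equiv), MeCN, 0 °C → rt
Reagents that add atoms: none
Why: The same copper-catalysed propargylic etherification should again select the hydroxyl para to the carbonyl, the most acidic and the only one not hydrogen-bonded to the ketone, and the reactive allenylidene electrophile is relied on to overcome the flanking vinyl and prenyl groups.

Step 12
Reactants: 17 [2,6-dihydroxy-4-(2-methylbut-3-yn-2-yloxy)-3-(3-methylbut-2-en-1-yl)-5-vinylphenyl][4-(triisopropylsilyloxy)phenyl]methanone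
Product: 18 [2,6-dihydroxy-4-(2-methylbut-3-en-2-yloxy)-3-(3-methylbut-2-en-1-yl)-5-vinylphenyl][4-(triisopropylsilyloxy)phenyl]methanone
Conditions: H2 (1 atm, 1 equiv uptake), Lindlar catalyst, quinoline, EtOAc, rt
Reagents that add atoms: none
Why: Lindlar semihydrogenation should reduce only the terminal alkyne, which outcompetes the styrenyl and trisubstituted alkenes for the poisoned palladium surface, provided the reaction is stopped after one equivalent of hydrogen.

Step 13
Reactants: 18 [2,6-dihydroxy-4-(2-methylbut-3-en-2-yloxy)-3-(3-methylbut-2-en-1-yl)-5-vinylphenyl][4-(triisopropylsilyloxy)phenyl]methanone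
Product: 19 [5,7-dihydroxy-2,2-dimethyl-8-(3-methylbut-2-en-1-yl)-2H-chromen-6-yl][4-(triisopropylsilyloxy)phenyl]methanone
Conditions: Grubbs second-generation catalyst (5 mol %), CH2Cl2 (0.01 M), 40 °C
Reagents that add atoms: none
Why: Ring-closing olefin metathesis: the ruthenium alkylidene should load on the accessible aryl vinyl group, add through a ruthenacyclobutane to the hindered but monosubstituted ether alkene, and cyclorevert to the C3=C4 bond with loss of ethene as the driving force. The closest known reaction type is the metathesis of 2-vinylaryl allyl ethers to 2H-chromenes, including 2,2-disubstituted cases. The one ring closed is the six-membered pyran, formed between the styrenyl carbon on C4a and the vinyl carbon on the quaternary C2, and because the ring allows only a cis alkene no stereocentre or alkene geometry has to be controlled. The step needs chemoselectivity among three alkenes, and substitution secures it: the two terminal alkenes close the six-membered ring quickly, whereas the trisubstituted prenyl alkene could at most close a seven-membered oxepine with loss of isobutene, a much slower process under these mild conditions. The regiochemistry of the pyran is fixed beforehand because its carbon and oxygen ends were installed separately, so neither chelated hydroxyl can take part. The neutral conditions should leave the ionisable tertiary allylic ether, the free phenols and the silyl ether intact.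

Step 14
Reactants: 19 [5,7-dihydroxy-2,2-dimethyl-8-(3-methylbut-2-en-1-yl)-2H-chromen-6-yl][4-(triisopropylsilyloxy)phenyl]methanone
Product: 20 vismiaphenone E, [5,7-dihydroxy-2,2-dimethyl-8-(3-methylbut-2-en-1-yl)-2H-chromen-6-yl](4-hydroxyphenyl)methanone
Conditions: TBAF (1.1 equiv), AcOH (1.1 equiv), THF, 0 °C
Reagents that add atoms: none
Why: Fluoride-mediated desilylation is driven by the strong Si–F bond and, buffered with acetic acid, should leave the chromene, the prenyl group and the chelated phenols untouched.

**Compound list**

1 | 4-hydroxybenzaldehyde | O=Cc1ccc(O)cc1 | starting material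
2 | 4-(triisopropylsilyloxy)benzaldehyde | O=Cc1ccc(O[Si](C(C)C)(C(C)C)C(C)C)cc1 | intermediate
3 | phloroglucinol | Oc1cc(O)cc(O)c1 | starting material
4 | 1,3,5-tris(methoxymethoxy)benzene | COCOc1cc(OCOC)cc(OCOC)c1 | intermediate
5 | 2,4,6-tris(methoxymethoxy)phenyllithium | [Li]c1c(OCOC)cc(OCOC)cc1OCOC | intermediate
6 | rac-[4-(triisopropylsilyloxy)phenyl][2,4,6-tris(methoxymethoxy)phenyl]methanol | COCOc1cc(OCOC)c(C(O)c2ccc(O[Si](C(C)C)(C(C)C)C(C)C)cc2)c(OCOC)c1 | intermediate
7 | [4-(triisopropylsilyloxy)phenyl][2,4,6-tris(methoxymethoxy)phenyl]methanone | COCOc1cc(OCOC)c(C(=O)c2ccc(O[Si](C(C)C)(C(C)C)C(C)C)cc2)c(OCOC)c1 | intermediate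
8 | (2,4,6-trihydroxyphenyl)[4-(triisopropylsilyloxy)phenyl]methanone | Oc1cc(O)c(C(=O)c2ccc(O[Si](C(C)C)(C(C)C)C(C)C)cc2)c(O)c1 | intermediate
9 | 3-chloro-3-methylbut-1-yne | C#CC(C)(C)Cl | starting material
10 | [2,6-dihydroxy-4-(2-methylbut-3-yn-2-yloxy)phenyl][4-(triisopropylsilyloxy)phenyl]methanone | C#CC(C)(C)Oc1cc(O)c(C(=O)c2ccc(O[Si](C(C)C)(C(C)C)C(C)C)cc2)c(O)c1 | intermediate
11 | [2,6-dihydroxy-4-(2-methylbut-3-en-2-yloxy)phenyl][4-(triisopropylsilyloxy)phenyl]methanone | C=CC(C)(C)Oc1cc(O)c(C(=O)c2ccc(O[Si](C(C)C)(C(C)C)C(C)C)cc2)c(O)c1 | intermediate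
12 | [2,6-dihydroxy-3-iodo-4-(2-methylbut-3-en-2-yloxy)phenyl][4-(triisopropylsilyloxy)phenyl]methanone | C=CC(C)(C)Oc1cc(O)c(C(=O)c2ccc(O[Si](C(C)C)(C(C)C)C(C)C)cc2)c(O)c1I | intermediate
13 | 3,5-dihydroxy-2-iodo-6-(3-methylbut-2-en-1-yl)-4-[4-(triisopropylsilyloxy)benzoyl]cyclohexa-2,4-dien-1-one (racemic, transient Claisen dienone) | O=C1C(I)=C(O)C(C(=O)c2ccc(O[Si](C(C)C)(C(C)C)C(C)C)cc2)=C(O)C1CC=C(C)C | intermediate
14 | [2,4,6-trihydroxy-3-iodo-5-(3-methylbut-2-en-1-yl)phenyl][4-(triisopropylsilyloxy)phenyl]methanone | CC(C)=CCc1c(O)c(I)c(O)c(C(=O)c2ccc(O[Si](C(C)C)(C(C)C)C(C)C)cc2)c1O | intermediate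
15 | tributyl(vinyl)stannane | C=C[Sn](CCCC)(CCCC)CCCC | starting material
16 | [2,4,6-trihydroxy-3-(3-methylbut-2-en-1-yl)-5-vinylphenyl][4-(triisopropylsilyloxy)phenyl]methanone | CC(C)=CCc1c(O)c(C=C)c(O)c(C(=O)c2ccc(O[Si](C(C)C)(C(C)C)C(C)C)cc2)c1O | intermediate
17 | [2,6-dihydroxy-4-(2-methylbut-3-yn-2-yloxy)-3-(3-methylbut-2-en-1-yl)-5-vinylphenyl][4-(triisopropylsilyloxy)phenyl]methanone | CC(C)=CCc1c(OC(C)(C)C#C)c(C=C)c(O)c(C(=O)c2ccc(O[Si](C(C)C)(C(C)C)C(C)C)cc2)c1O | intermediate
18 | [2,6-dihydroxy-4-(2-methylbut-3-en-2-yloxy)-3-(3-methylbut-2-en-1-yl)-5-vinylphenyl][4-(triisopropylsilyloxy)phenyl]methanone | CC(C)=CCc1c(OC(C)(C)C=C)c(C=C)c(O)c(C(=O)c2ccc(O[Si](C(C)C)(C(C)C)C(C)C)cc2)c1O | intermediate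
19 | [5,7-dihydroxy-2,2-dimethyl-8-(3-methylbut-2-en-1-yl)-2H-chromen-6-yl][4-(triisopropylsilyloxy)phenyl]methanone (4'-O-triisopropylsilyl vismiaphenone E) | CC(C)=CCc1c(O)c(C(=O)c3ccc(O[Si](C(C)C)(C(C)C)C(C)C)cc3)c(O)c2c1OC(C)(C)C=C2 | intermediate
20 | vismiaphenone E, [5,7-dihydroxy-2,2-dimethyl-8-(3-methylbut-2-en-1-yl)-2H-chromen-6-yl](4-hydroxyphenyl)methanone | CC(C)=CCc1c(O)c(C(=O)c2ccc(O)cc2)c(O)c2c1OC(C)(C)C=C2 | target

**Step count**

Total steps: 14. Longest linear sequence: 13 steps (steps 2 to 14, from phloroglucinol); step 1 is a one-step side branch that joins at step 3.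

**Steps most likely to fail, with fallbacks**

Step 8. The iodination may run on to the di-iodide or stall, because both open ring positions are equally activated and only sterics and the first iodine distinguish them. The fallback reverses the order so that a single ring position is left when iodine is introduced. Setting out from 11, heating in toluene at 110 °C should give, through the transient dienone 3,5-dihydroxy-6-(3-methylbut-2-en-1-yl)-4-[4-(triisopropylsilyloxy)benzoyl]cyclohexa-2,4-dien-1-one F1, the prenylated triol [2,4,6-trihydroxy-3-(3-methylbut-2-en-1-yl)phenyl][4-(triisopropylsilyloxy)phenyl]methanone F2. Its one remaining ring CH would then be iodinated as the phenoxide with I2 and NaHCO3 in aqueous THF at 0 °C, where ring substitution of the phloroglucinol anion should outrun attack on the prenyl alkene. This comes back to the route at 14.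

Step 10. The coupling may suffer proto-deiodination or slow transmetalation at an electron-rich iodide flanked by two free hydroxyls, and the vinylphenol formed may oligomerise at 90 °C. The fallback couples on a masked, electron-poorer ring. From 14, Ac2O, pyridine and DMAP should give the triacetate 2-iodo-4-(3-methylbut-2-en-1-yl)-6-[4-(triisopropylsilyloxy)benzoyl]benzene-1,3,5-triyl triacetate F3. Stille coupling of this non-acidic iodide with 15 (Pd(PPh3)4, toluene, 90 °C) would give 2-(3-methylbut-2-en-1-yl)-4-[4-(triisopropylsilyloxy)benzoyl]-6-vinylbenzene-1,3,5-triyl triacetate F4. Aminolysis of the three aryl acetates with NH3 in MeOH at 0 °C, which an aryl triisopropylsilyl ether should survive, returns to the route at 16.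

Step 11. Ether formation at an oxygen flanked by vinyl and prenyl groups may be slow, and the ambident phenoxide of the fully substituted acylphloroglucinol may instead be alkylated on carbon with dearomatisation. The fallback is a palladium-catalysed decarboxylative O-allylation (Tsuji–Trost type), in which the phenoxide attacks the more substituted end of a π-prenyl palladium complex and gives the tertiary allyl ether directly. The reagent tert-butyl 2-methylbut-3-en-2-yl carbonate F5 would be made from 2-methylbut-3-en-2-ol with n-BuLi and Boc2O in THF. Treating 16 with F5 and Pd(PPh3)4 in THF at 0 °C, stopped early to avoid equilibration of the branched ether to the linear one, leads from 16 straight to 18. This also bypasses 17 and the semihydrogenation of step 12, whose own risk is over-reduction of the styrenyl alkene.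

**Further compounds**

F1 | step 8 | 3,5-dihydroxy-6-(3-methylbut-2-en-1-yl)-4-[4-(triisopropylsilyloxy)benzoyl]cyclohexa-2,4-dien-1-one (racemic, transient) | O=C1C=C(O)C(C(=O)c2ccc(O[Si](C(C)C)(C(C)C)C(C)C)cc2)=C(O)C1CC=C(C)C
F2 | step 8 | [2,4,6-trihydroxy-3-(3-methylbut-2-en-1-yl)phenyl][4-(triisopropylsilyloxy)phenyl]methanone | CC(C)=CCc1c(O)cc(O)c(C(=O)c2ccc(O[Si](C(C)C)(C(C)C)C(C)C)cc2)c1O
F3 | step 10 | 2-iodo-4-(3-methylbut-2-en-1-yl)-6-[4-(triisopropylsilyloxy)benzoyl]benzene-1,3,5-triyl triacetate | CC(C)=CCc1c(OC(C)=O)c(I)c(OC(C)=O)c(C(=O)c2ccc(O[Si](C(C)C)(C(C)C)C(C)C)cc2)c1OC(C)=O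
F4 | step 10 | 2-(3-methylbut-2-en-1-yl)-4-[4-(triisopropylsilyloxy)benzoyl]-6-vinylbenzene-1,3,5-triyl triacetate | CC(C)=CCc1c(OC(C)=O)c(C=C)c(OC(C)=O)c(C(=O)c2ccc(O[Si](C(C)C)(C(C)C)C(C)C)cc2)c1OC(C)=O
F5 | step 11 | tert-butyl 2-methylbut-3-en-2-yl carbonate | C=CC(C)(C)OC(=O)OC(C)(C)C
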